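The route hinges on making the bond between the 3,4-dimethoxyphenyl ring and C1, counting the chain from the ArCH(OH) carbon (C1) via the branch-point CH (C2) and the allylic CH2 (C3) to the alkene carbon next to it (C4). If the C1 hydroxyl is acylated by C4 at the carboxyl oxidation level, the five atoms O, C1, C2, C3 and C4 form the γ-butyrolactone of natural isocitric acid, whose C2 centre is already correct. The key step, in one operation, exchanges the C1 carboxyl of that lactone, as its cis N-hydroxyphthalimide ester with C2 bearing a silyloxymethyl group, for the aryl ring by nickel-catalysed electroreductive decarboxylative coupling, fixing C1 trans to C2.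

Key step: step 6

Remark on the chemistry: benzyl alcohol is assumed to open anhydride 3 at the carbonyl on the oxygen-bearing ring carbon, as O-acylmalic anhydrides are opened; natural (1R,2S)-isocitric acid gives the cis (2R,3S) lactone, and reducing its C3 carboxyl changes that descriptor to R without touching the centre.

Step 1
Reactants: 1 potassium hydrogen (1R,2S)-isocitrate
Product: 3 (3aS,6aR)-dihydrofuro[3,4-b]furan-2,4,6(3H)-trione, via lactone diacid 2 (not isolated)
Conditions: aq. HCl (1 equiv), evaporate, 100 °C, vacuum; then Ac2O, 70 °C; filter off KCl, evaporate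
Reagents that add atoms: none
Why: Acidification frees the hydroxy triacid, which closes the γ-lactone on heating (lactonisation), and acetic anhydride then dehydrates its two cis carboxyl groups to the five-membered cyclic anhydride without breaking a bond to either stereocentre.

Step 2
Reactants: 3 (3aS,6aR)-dihydrofuro[3,4-b]furan-2,4,6(3H)-trione
Product: 4 (2R,3S)-2-[(benzyloxy)carbonyl]-5-oxotetrahydrofuran-3-carboxylic acid
Conditions: BnOH (1.1 equiv), CH2Cl2, 0 °C to rt, no base
Reagents that add atoms: benzyl alcohol, OCc1ccccc1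
Why: Uncatalysed alcoholysis of an unsymmetrical cyclic anhydride (anhydride ring-opening) should take place at the more electrophilic carbonyl, the one on the ring carbon that carries the lactone oxygen, which leaves the other carboxyl free for reduction.

Step 3
Reactants: 4 (2R,3S)-2-[(benzyloxy)carbonyl]-5-oxotetrahydrofuran-3-carboxylic acid
Product: 6 benzyl (2R,3R)-3-{[(tert-butyldimethylsilyl)oxy]methyl}-5-oxotetrahydrofuran-2-carboxylate, via hydroxy ester 5 (not isolated)
Conditions: BH3·SMe2, THF, 0 °C to rt; MeOH, evaporate; then TBSCl, imidazole, DMF, 0 °C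
Reagents that add atoms: tert-butyldimethylsilyl chloride, CC(C)(C)[Si](C)(C)Cl
Why: Borane reduces a free carboxylic acid far faster than an ester or a lactone (chemoselective borane reduction), and silylating the crude primary alcohol before isolation keeps it from lactonising onto the cis benzyl ester.

Step 4
Reactants: 6 benzyl (2R,3R)-3-{[(tert-butyldimethylsilyl)oxy]methyl}-5-oxotetrahydrofuran-2-carboxylate
Product: 7 (2R,3R)-3-{[(tert-butyldimethylsilyl)oxy]methyl}-5-oxotetrahydrofuran-2-carboxylic acid
Conditions: H2 (1 atm), Pd/C (10 wt %), EtOAc, rt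
Reagents that add atoms: none
Why: Hydrogenolysis of the benzyl ester over palladium in a non-protic solvent should leave the silyl ether and the lactone untouched.

Step 5
Reactants: 7 (2R,3R)-3-{[(tert-butyldimethylsilyl)oxy]methyl}-5-oxotetrahydrofuran-2-carboxylic acid
Product: 8 1,3-dioxoisoindolin-2-yl (2R,3R)-3-{[(tert-butyldimethylsilyl)oxy]methyl}-5-oxotetrahydrofuran-2-carboxylate (cis)
Conditions: N-hydroxyphthalimide, N,N'-diisopropylcarbodiimide, DMAP (cat.), CH2Cl2, 0 °C to rt
Reagents that add atoms: N-hydroxyphthalimide, O=C1c2ccccc2C(=O)N1O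
Why: Carbodiimide coupling (Steglich-type esterification) gives the redox-active ester, and the silylated hydroxyl cannot attack it.

Step 6
Reactants: 8 1,3-dioxoisoindolin-2-yl (2R,3R)-3-{[(tert-butyldimethylsilyl)oxy]methyl}-5-oxotetrahydrofuran-2-carboxylate; 9 4-iodo-1,2-dimethoxybenzene (3 equiv)
Product: 10 (4R,5S)-4-{[(tert-butyldimethylsilyl)oxy]methyl}-5-(3,4-dimethoxyphenyl)dihydrofuran-2(3H)-one (trans)
Conditions: NiCl2(MeOCH2CH2OMe) (20 mol %), 4,4'-di-tert-butyl-2,2'-bipyridine (20 mol %), LiBr (electrolyte), DMA, undivided cell, reticulated vitreous carbon cathode, sacrificial Zn anode, constant current, rt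
Reagents that add atoms: none
Why: Cathodic reduction turns divalent nickel into zerovalent nickel, which inserts into the C–I bond of 9, while single-electron reduction of the phthalimide ester (by low-valent nickel or at the cathode) cleaves the N–O bond and expels CO2 to leave a planar α-acyloxy radical at C1, the ring carbon bonded to the ring oxygen, so the configuration of that carbon in 8 no longer matters. The divalent aryl nickel species traps the radical and the resulting trivalent nickel species forms the C1–aryl bond by reductive elimination, after which monovalent nickel is reduced again at the cathode. The closest known reaction type is the nickel-catalysed electroreductive cross-electrophile decarboxylative arylation of N-hydroxyphthalimide esters, those of α-oxy acids included, with aryl iodides. No ring is closed. The one new stereocentre, C1, is controlled by the existing C2 centre: nickel reaches the envelope-shaped lactone radical from the face opposite the neighbouring CH2OTBS group, which should give the trans (4R,5S) lactone. The step needs this trans selectivity and tolerance of the electron-rich arene; the bulk of the vicinal substituent and the net reducing medium should provide both, and the trans isomer is also the more stable one.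

Step 7
Reactants: 10 (4R,5S)-4-{[(tert-butyldimethylsilyl)oxy]methyl}-5-(3,4-dimethoxyphenyl)dihydrofuran-2(3H)-one
Product: 11 (4R,5S)-4-{[(tert-butyldimethylsilyl)oxy]methyl}-5-(3,4-dimethoxyphenyl)tetrahydrofuran-2-ol (mixture of anomers)
Conditions: i-Bu2AlH (1.2 equiv), CH2Cl2, −78 °C; aq. potassium sodium tartrate
Reagents that add atoms: none
Why: Partial reduction of a γ-lactone with i-Bu2AlH at low temperature stops at the aluminium hemiacetal (lactone-to-lactol reduction) and should not affect the silyl ether or the aryl ethers.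

Step 8
Reactants: 11 (4R,5S)-4-{[(tert-butyldimethylsilyl)oxy]methyl}-5-(3,4-dimethoxyphenyl)tetrahydrofuran-2-ol; 12 diethyl (4-methoxybenzyl)phosphonate (3 equiv)
Product: 15 (1S,2R)-1-(3,4-dimethoxyphenyl)-2-[(2E)-3-(4-methoxyphenyl)prop-2-en-1-yl]propane-1,3-diol, via phosphonate carbanion 13 (not isolated), via silyl ether 14 (not isolated)
Conditions: 12, KOt-Bu (3.2 equiv), THF, 0 °C; add 11, 0 °C to rt; then n-Bu4NF, THF, rt; aq. NH4Cl work-up
Reagents that add atoms: none
Why: The potassium carbanion of the benzylic phosphonate intercepts the open hydroxy aldehyde form of the lactol in a Horner–Wadsworth–Emmons olefination, whose reversible addition favours the E styrene, and fluoride then removes the silyl group from whichever oxygen it occupies after any base-induced 1,3 migration, while C1 and C2 have no acidic hydrogen and keep their configuration.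

Step 9
Reactants: 16 (E)-but-2-enal (crotonaldehyde)
Product: 17 (2Z)-2-iodobut-2-enal
Conditions: I2, K2CO3, DMAP (cat.), THF/H2O (1:1), rt
Reagents that add atoms: iodine, II
Why: Amine-catalysed α-iodination of an enal (conjugate addition of the pyridine base, iodination of the enolate, elimination) should give the more stable Z isomer, with iodine cis to the methyl group.

Step 10
Reactants: 17 (2Z)-2-iodobut-2-enal
Product: 18 (2Z)-2-iodobut-2-en-1-ol
Conditions: NaBH4, CeCl3·7H2O, MeOH, 0 °C
Reagents that add atoms: none
Why: Luche 1,2-reduction converts the enal into the allylic alcohol without touching the vinyl iodide or the alkene geometry.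

Step 11
Reactants: 18 (2Z)-2-iodobut-2-en-1-ol
Product: 19 tert-butyl{[(2Z)-2-iodobut-2-en-1-yl]oxy}dimethylsilane
Conditions: TBSCl, imidazole, CH2Cl2, rt
Reagents that add atoms: tert-butyldimethylsilyl chloride, CC(C)(C)[Si](C)(C)Cl
Why: Routine silyl ether formation on a primary allylic alcohol.

Step 12
Reactants: 19 tert-butyl{[(2Z)-2-iodobut-2-en-1-yl]oxy}dimethylsilane
Product: 21 (2Z)-2-{[(tert-butyldimethylsilyl)oxy]methyl}but-2-enoic acid, via vinyllithium 20 (not isolated)
Conditions: t-BuLi (2.1 equiv), Et2O, −78 °C; CO2 (gas), −78 to 0 °C; cold aq. HCl to pH 3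
Reagents that add atoms: carbon dioxide, O=C=O
Why: Iodine–lithium exchange on an alkenyl iodide and carboxylation of the alkenyllithium both proceed with retention of geometry, so the carboxyl should end up cis to the methyl group (Z acid), and the low temperature with immediate quench suppresses silyl migration and β-elimination.

Step 13
Reactants: 15 (1S,2R)-1-(3,4-dimethoxyphenyl)-2-[(2E)-3-(4-methoxyphenyl)prop-2-en-1-yl]propane-1,3-diol; 21 (2Z)-2-{[(tert-butyldimethylsilyl)oxy]methyl}but-2-enoic acid (1.1 equiv)
Product: 23 (2R,4E)-2-[(S)-(3,4-dimethoxyphenyl)(hydroxy)methyl]-5-(4-methoxyphenyl)pent-4-en-1-yl (2Z)-2-{[(tert-butyldimethylsilyl)oxy]methyl}but-2-enoate, via mixed anhydride 22 (not isolated)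
Conditions: 21, 2,4,6-trichlorobenzoyl chloride, Et3N, toluene, rt; then 15, DMAP (0.3 equiv), 0 °C to rt
Reagents that add atoms: none
Why: Yamaguchi esterification through the 2,4,6-trichlorobenzoyl mixed anhydride should acylate the primary hydroxyl in preference to the hindered secondary benzylic one and is known to transfer angelate-type Z acyl groups with their geometry intact.

Step 14
Reactants: 23 (2R,4E)-2-[(S)-(3,4-dimethoxyphenyl)(hydroxy)methyl]-5-(4-methoxyphenyl)pent-4-en-1-yl (2Z)-2-{[(tert-butyldimethylsilyl)oxy]methyl}but-2-enoate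
Product: 24 (2R,4E)-2-[(S)-(3,4-dimethoxyphenyl)(hydroxy)methyl]-5-(4-methoxyphenyl)pent-4-en-1-yl (2Z)-2-(hydroxymethyl)but-2-enoate (CNP0280662.1)
Conditions: HF·pyridine, pyridine, THF, 0 °C to rt
Reagents that add atoms: none
Why: Buffered HF·pyridine cleaves the primary silyl ether (fluoride desilylation) under non-basic conditions, so neither acyl migration to the benzylic hydroxyl nor ionisation of the electron-rich benzylic alcohol should intervene.

Compound list
1 | potassium hydrogen (1R,2S)-isocitrate (monopotassium salt of natural isocitric acid) | OC(=O)C[C@H](C(=O)O)[C@@H](O)C(=O)[O-].[K+] | starting material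
2 | (2R,3S)-5-oxotetrahydrofuran-2,3-dicarboxylic acid (cis; isocitric acid lactone) | OC(=O)[C@H]1CC(=O)O[C@H]1C(=O)O | intermediate
3 | (3aS,6aR)-dihydrofuro[3,4-b]furan-2,4,6(3H)-trione (cis-fused cyclic anhydride of 2) | O=C1C[C@@H]2C(=O)OC(=O)[C@@H]2O1 | intermediate
4 | (2R,3S)-2-[(benzyloxy)carbonyl]-5-oxotetrahydrofuran-3-carboxylic acid | OC(=O)[C@H]1CC(=O)O[C@H]1C(=O)OCc1ccccc1 | intermediate
5 | benzyl (2R,3R)-3-(hydroxymethyl)-5-oxotetrahydrofuran-2-carboxylate | OC[C@H]1CC(=O)O[C@H]1C(=O)OCc1ccccc1 | intermediate
6 | benzyl (2R,3R)-3-{[(tert-butyldimethylsilyl)oxy]methyl}-5-oxotetrahydrofuran-2-carboxylate | CC(C)(C)[Si](C)(C)OC[C@H]1CC(=O)O[C@H]1C(=O)OCc1ccccc1 | intermediate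
7 | (2R,3R)-3-{[(tert-butyldimethylsilyl)oxy]methyl}-5-oxotetrahydrofuran-2-carboxylic acid | CC(C)(C)[Si](C)(C)OC[C@H]1CC(=O)O[C@H]1C(=O)O | intermediate
8 | 1,3-dioxoisoindolin-2-yl (2R,3R)-3-{[(tert-butyldimethylsilyl)oxy]methyl}-5-oxotetrahydrofuran-2-carboxylate (cis) | CC(C)(C)[Si](C)(C)OC[C@H]1CC(=O)O[C@H]1C(=O)ON1C(=O)c2ccccc2C1=O | intermediate
9 | 4-iodo-1,2-dimethoxybenzene | COc1ccc(I)cc1OC | starting material
10 | (4R,5S)-4-{[(tert-butyldimethylsilyl)oxy]methyl}-5-(3,4-dimethoxyphenyl)dihydrofuran-2(3H)-one (trans) | CC(C)(C)[Si](C)(C)OC[C@H]1CC(=O)O[C@@H]1c1ccc(OC)c(OC)c1 | intermediate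
11 | (4R,5S)-4-{[(tert-butyldimethylsilyl)oxy]methyl}-5-(3,4-dimethoxyphenyl)tetrahydrofuran-2-ol (mixture of anomers) | CC(C)(C)[Si](C)(C)OC[C@H]1CC(O)O[C@@H]1c1ccc(OC)c(OC)c1 | intermediate
12 | diethyl (4-methoxybenzyl)phosphonate | CCOP(=O)(Cc1ccc(OC)cc1)OCC | starting material
13 | potassium salt of the benzylic carbanion of 12 | CCOP(=O)([CH-]c1ccc(OC)cc1)OCC.[K+] | intermediate
14 | (1S,2R,4E)-2-{[(tert-butyldimethylsilyl)oxy]methyl}-1-(3,4-dimethoxyphenyl)-5-(4-methoxyphenyl)pent-4-en-1-ol | CC(C)(C)[Si](C)(C)OC[C@@H](C/C=C/c1ccc(OC)cc1)[C@H](O)c1ccc(OC)c(OC)c1 | intermediate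
15 | (1S,2R)-1-(3,4-dimethoxyphenyl)-2-[(2E)-3-(4-methoxyphenyl)prop-2-en-1-yl]propane-1,3-diol | OC[C@@H](C/C=C/c1ccc(OC)cc1)[C@H](O)c1ccc(OC)c(OC)c1 | intermediate
16 | (E)-but-2-enal (crotonaldehyde) | C/C=C/C=O | starting material
17 | (2Z)-2-iodobut-2-enal | C/C=C(\I)C=O | intermediate
18 | (2Z)-2-iodobut-2-en-1-ol | C/C=C(\I)CO | intermediate
19 | tert-butyl{[(2Z)-2-iodobut-2-en-1-yl]oxy}dimethylsilane | C/C=C(\I)CO[Si](C)(C)C(C)(C)C | intermediate
20 | [(2E)-1-{[tert-butyl(dimethyl)silyl]oxy}but-2-en-2-yl]lithium (lithium cis to the methyl group) | C/C=C(\[Li])CO[Si](C)(C)C(C)(C)C | intermediate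
21 | (2Z)-2-{[(tert-butyldimethylsilyl)oxy]methyl}but-2-enoic acid | C/C=C(/CO[Si](C)(C)C(C)(C)C)C(=O)O | intermediate
22 | (2Z)-2-{[(tert-butyldimethylsilyl)oxy]methyl}but-2-enoic 2,4,6-trichlorobenzoic anhydride | C/C=C(/CO[Si](C)(C)C(C)(C)C)C(=O)OC(=O)c1c(Cl)cc(Cl)cc1Cl | intermediate
23 | (2R,4E)-2-[(S)-(3,4-dimethoxyphenyl)(hydroxy)methyl]-5-(4-methoxyphenyl)pent-4-en-1-yl (2Z)-2-{[(tert-butyldimethylsilyl)oxy]methyl}but-2-enoate | C/C=C(/CO[Si](C)(C)C(C)(C)C)C(=O)OC[C@@H](C/C=C/c1ccc(OC)cc1)[C@H](O)c1ccc(OC)c(OC)c1 | intermediate
24 | (2R,4E)-2-[(S)-(3,4-dimethoxyphenyl)(hydroxy)methyl]-5-(4-methoxyphenyl)pent-4-en-1-yl (2Z)-2-(hydroxymethyl)but-2-enoate | C/C=C(/CO)C(=O)OC[C@@H](C/C=C/c1ccc(OC)cc1)[C@H](O)c1ccc(OC)c(OC)c1 | target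

Total step count: 14.
Longest linear sequence: 10 steps (steps 1 to 8, then 13 and 14); steps 9 to 12 build the acid side chain separately.

Steps most likely to fail

Step 6. The radical may be reduced further or abstract hydrogen before the aryl nickel species captures it, or capture may occur with poor facial selectivity. The fallback sets out from acid 7 and uses metallaphotoredox decarboxylative arylation with 9 (Ir[dF(CF3)ppy]2(dtbbpy)PF6, NiCl2(MeOCH2CH2OMe), 4,4'-di-tert-butyl-2,2'-bipyridine, Cs2CO3, DMF, blue light, rt). There the carboxylate is oxidised by the excited photocatalyst and no activated ester is reduced, so the same C1 radical forms slowly with no stoichiometric reductant in the flask. This is known chemistry for α-oxy acids and comes back to the route at lactone 10; it makes no compound outside the list (F0).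

Step 8. The lactol may fail to open and olefinate cleanly, through enolisation of the aldehyde by the strongly basic carbanion, slow collapse of the β-oxido phosphonate, or erosion of alkene geometry. The fallback sets out from lactol 11. Wittig methylenation with Ph3P=CH2 (from Ph3PCH3Br and KOt-Bu, THF, 0 °C to rt), the classic opening of a lactol by a reactive unstabilised ylide, should give the terminal alkene (1S,2R)-2-{[(tert-butyldimethylsilyl)oxy]methyl}-1-(3,4-dimethoxyphenyl)pent-4-en-1-ol F1. Cross-metathesis of F1 with 4-methoxystyrene (second-generation Hoveyda–Grubbs catalyst, (H2IMes)Cl2Ru=CH(C6H4-2-Oi-Pr), CH2Cl2, 40 °C) should then give the E styrene and comes back to the route at silyl ether 14, which n-Bu4NF converts into 15 as in step 8.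

Step 2. Benzyl alcohol may attack the wrong anhydride carbonyl and give regioisomeric monoesters. The fallback sets out from lactone diacid 2, isolated after the first half of step 1. One equivalent of dicyclohexylamine ionises mainly the more acidic carboxyl, the one on the oxygen-bearing ring carbon, and benzyl bromide in DMF at rt alkylates that carboxylate. Selection then rests on acidity in an O-alkylation and not on carbonyl electrophilicity in an acyl substitution; this is the known way to benzylate the more acidic carboxyl of a diacid selectively. It comes back to the route at 4 and makes no compound outside the list (F0).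

Further compounds
F0 | step 6 | none | none
F1 | step 8 | (1S,2R)-2-{[(tert-butyldimethylsilyl)oxy]methyl}-1-(3,4-dimethoxyphenyl)pent-4-en-1-ol | CC(C)(C)[Si](C)(C)OC[C@@H](CC=C)[C@H](O)c1ccc(OC)c(OC)c1
F0 | step 2 | none | none
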